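**Strategy.** The target is the C2-symmetric head-to-head [2+2] dimer of one lindenane butenolide, so the synthesis rests on that monomer and on its ring B (C5–C10). A catalytic enantioselective Diels–Alder reaction of 2-(triisopropylsilyloxy)buta-1,3-diene with (E)-3-methylpent-2-en-4-ynal forms C5–C6 and C9–C10 together. It exploits the trans disposition of C4 and C1 across the C5–C10 junction of rings A and B, which is simply the E geometry of the dienophile, creates the quaternary C10, and leaves the C8 oxygen as a C7=C8 enol ether. Carbenoid cyclopropanation then closes ring A, pyruvate builds the butenolide, and light joins C8–C8′ and C9–C9′.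

Key step: step 3

Remark on numbering: lindenane numbering is used throughout (C1–C2–C3 cyclopropane with C2 the CH2; C4 carries the C15 methylidene; C5 and C10 are the junction of rings A and B; C6–C9 complete ring B; C11–C13 belong to the lactone, C12 being the carbonyl; C14 is the methyl on C10; primed numbers are the second half of the dimer). α is the face of H-5, β the face of C14.

Assumption: (E)-3-methylpent-2-en-4-yn-1-ol, methyl vinyl ketone and ethyl pyruvate are taken as commercial.

**Step 1**
Reactants: 1 methyl vinyl ketone (but-3-en-2-one)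
Product: 2 2-(triisopropylsilyloxy)buta-1,3-diene
Conditions: TIPSOTf, Et3N, CH2Cl2, 0 °C → rt
Reagents that add atoms: triisopropylsilyl trifluoromethanesulfonate, CC(C)[Si](C(C)C)(C(C)C)OS(=O)(=O)C(F)(F)F
Why: Soft enolisation and O-silylation of the methyl ketone gives the cross-conjugated 2-silyloxydiene, the bulky silyl group being chosen so that the enol ether survives to step 9.

**Step 2**
Reactants: 3 (E)-3-methylpent-2-en-4-yn-1-ol
Product: 4 (E)-3-methylpent-2-en-4-ynal
Conditions: activated MnO2, CH2Cl2, rt; used at once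
Reagents that add atoms: none
Why: MnO2 oxidises the allylic alcohol selectively and should leave the alkyne and the E double bond (formyl cis to methyl, trans to ethynyl) untouched.

**Step 3**
Reactants: 2 2-(triisopropylsilyloxy)buta-1,3-diene; 4 (E)-3-methylpent-2-en-4-ynal
Product: 5 (1R,6R)-6-ethynyl-6-methyl-4-(triisopropylsilyloxy)cyclohex-3-ene-1-carbaldehyde (formyl and ethynyl trans)
Conditions: (S)-1-(2-methylphenyl)-3,3-diphenyltetrahydro-1H,3H-pyrrolo[1,2-c][1,3,2]oxazaborole (20 mol%), HN(SO2CF3)2 (18 mol%), 2 (2 equiv), CH2Cl2, −78 → −20 °C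
Reagents that add atoms: none
Why: The protonated oxazaborolidine binds the formyl oxygen of 4 (s-trans enal, formyl C–H···O contact) and lowers the LUMO of C5=C10, which then undergoes a concerted, asynchronous, suprafacial Diels–Alder [4π+2π] cycloaddition with s-cis 2; this is the known cationic-oxazaborolidine Diels–Alder reaction of enals with 2-silyloxydienes, applied here to a β,β-disubstituted enal. Ring B is closed as a six-membered carbocycle by intermolecular formation of both σ bonds, C9–C10 from the diene CH2 next to the silyloxy carbon and C5–C6 from the other terminus. C5 and C10 are the new stereocentres: their relative configuration (C4 formyl and C1 ethynyl trans, as the trans ring junction requires) is the stereospecific transcription of the E alkene, and their absolute configuration should follow from diene attack on the Re face of C5, the face left open when a phenyl group of the (S)-catalyst covers the other. The step needs para regioselectivity, which comes from matching the large HOMO coefficient of that diene CH2 with the large LUMO coefficient at C10, so that the oxygen lands on C8 and the enol ether on C7=C8. It also needs chemoselectivity for the enal C=C over the alkyne and over 1,2-addition to the formyl group; this rests on the direct conjugation of C5=C10 with the activated carbonyl, the small size of the ethynyl group at C10 and the bulky silyl group, which disfavours silyl-transfer pathways.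

**Step 4**
Reactants: 5 Diels–Alder adduct
Product: 6 2-[(1R,6R)-6-ethynyl-6-methyl-4-(triisopropylsilyloxy)cyclohex-3-en-1-yl]oxirane (both epimers at the oxirane CH, C4)
Conditions: Me3S+ I−, n-BuLi, THF, −10 °C; then 5, −78 → 0 °C
Reagents that add atoms: trimethylsulfonium iodide, C[S+](C)C.[I-]
Why: Corey–Chaykovsky epoxidation (ylide addition to the aldehyde, then ring closure of the betaine) supplies C3; addition should outrun enolisation at C5 at low temperature, and the C4 centre is erased in step 7.

**Step 5**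
Reactants: 6 ethynyl oxirane
Product: 7 2-[(1R,6S)-6-ethenyl-6-methyl-4-(triisopropylsilyloxy)cyclohex-3-en-1-yl]oxirane
Conditions: H2 (1 atm), 5% Pd/CaCO3 poisoned with Pb(OAc)2, quinoline, EtOAc, rt
Reagents that add atoms: none
Why: Lindlar semi-hydrogenation stops at the terminal alkene (C1=C2) and should not touch the trisubstituted enol ether or the oxirane.

**Step 6**
Reactants: 7 vinyl oxirane
Product: 9 (1aR,1bS,5aR,6aS)-1b-methyl-3-(triisopropylsilyloxy)-1,1a,1b,2,5,5a,6,6a-octahydrocyclopropa[a]inden-6-ol (trans ring junction, cyclopropane CH2 syn to the C10 methyl, both C4 epimers), via lithiated oxirane 8 (not isolated)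
Conditions: lithium 2,2,6,6-tetramethylpiperidide (LiTMP, from the amine and n-BuLi, 2.5 equiv), t-BuOMe, 0 °C → rt
Reagents that add atoms: none
Why: Hodgson cyclopropanation: LiTMP lithiates the oxirane CH2 and the carbenoid adds to the C10 vinyl group, closing ring A trans-fused (both tethers equatorial on ring B) with a cis-fused cyclopropane; C2 is expected syn to C14 because the vinyl rotamer that reacts keeps its CH2 terminus away from C9 and the C8 silyloxy group.

**Step 7**
Reactants: 9 tricyclic alcohol
Product: 10 (1aR,1bS,5aR,6aS)-1b-methyl-3-(triisopropylsilyloxy)-1a,1b,2,5,5a,6a-hexahydrocyclopropa[a]inden-6(1H)-one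
Conditions: Dess–Martin periodinane, pyridine, CH2Cl2, 0 °C → rt
Reagents that add atoms: none
Why: Dess–Martin oxidation of the cyclopropyl carbinol converges both C4 epimers on one ketone, with pyridine buffering the acetic acid so that the enol ether survives.

**Step 8**
Reactants: 10 tricyclic ketone
Product: 11 (1aR,1bS,5aS,6aS)-1b-methyl-6-methylidene-3-(triisopropylsilyloxy)-1,1a,1b,2,5,5a,6,6a-octahydrocyclopropa[a]indene
Conditions: Ph3PCH3Br, KOt-Bu, THF, 0 °C → rt
Reagents that add atoms: methyltriphenylphosphonium bromide, C[P+](c1ccccc1)(c1ccccc1)c1ccccc1.[Br-]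
Why: Wittig methylenation installs C15; a slight deficit of base and low temperature are meant to keep the epimerisable C5 (trans junction) intact.

**Step 9**
Reactants: 11 silyl enol ether; 12 ethyl pyruvate
Product: 13 ethyl 2-hydroxy-2-[(1aR,1bS,5aS,6aS)-1b-methyl-6-methylidene-3-oxodecahydrocyclopropa[a]inden-4-yl]propanoate (mixture at C7 and C11)
Conditions: TiCl4 (1.1 equiv), CH2Cl2, −78 °C
Reagents that add atoms: none
Why: Mukaiyama aldol addition: C7 of the regiodefined C7=C8 enol ether attacks the TiCl4-chelated keto group of pyruvate, so the C7–C11 bond forms with no C7/C9 ambiguity; the two new centres are erased in step 10.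

**Step 10**
Reactants: 13 aldol adduct
Product: 15 chloranthalactone A, (1R,3S,5S,10S)-lindena-4(15),7(11),8-trien-12,8-olide, via alkylidene keto ester 14 (not isolated)
Conditions: p-TsOH·H2O (cat.), toluene, 80 °C, Dean–Stark
Reagents that add atoms: none
Why: Acid-catalysed dehydration of the tertiary aldol gives the 2-alkylidene ketone, whose C8 carbonyl can enolise only towards C9 and then lactonises (5-exo-trig acyl substitution, loss of ethanol) to the γ-alkylidene butenolide with C7=C11 and C8=C9.

**Step 11**
Reactants: 15 chloranthalactone A (two molecules)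
Product: 16 target, the head-to-head cyclobutane dimer (C8–C8′ and C9–C9′ bonds, both on the α faces)
Conditions: hν (high-pressure Hg lamp, Pyrex filter), degassed hexane, rt
Reagents that add atoms: none
Why: [2+2] photodimerisation of the C8=C9 enol-lactone double bonds: C9–C9′ bonding first gives the doubly α-oxy, allylic 1,4-biradical that closes at C8–C8′ (head-to-head), and each monomer should react on its α face, anti to the axial C14 methyl, which for two molecules of the same enantiomer sets C8, C9, C8′ and C9′ as in the C2-symmetric target.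

**Compound list**
1 | methyl vinyl ketone | CC(=O)C=C | starting material
2 | 2-(triisopropylsilyloxy)buta-1,3-diene | C=CC(=C)O[Si](C(C)C)(C(C)C)C(C)C | intermediate
3 | (E)-3-methylpent-2-en-4-yn-1-ol | OC/C=C(\C)C#C | starting material
4 | (E)-3-methylpent-2-en-4-ynal | O=C/C=C(\C)C#C | intermediate
5 | (1R,6R)-6-ethynyl-6-methyl-4-(triisopropylsilyloxy)cyclohex-3-ene-1-carbaldehyde | O=C[C@@H]1CC=C(O[Si](C(C)C)(C(C)C)C(C)C)C[C@@]1(C)C#C | intermediate
6 | 2-[(1R,6R)-6-ethynyl-6-methyl-4-(triisopropylsilyloxy)cyclohex-3-en-1-yl]oxirane (oxirane CH epimers) | C1OC1[C@@H]2CC=C(O[Si](C(C)C)(C(C)C)C(C)C)C[C@@]2(C)C#C | intermediate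
7 | 2-[(1R,6S)-6-ethenyl-6-methyl-4-(triisopropylsilyloxy)cyclohex-3-en-1-yl]oxirane (oxirane CH epimers) | C1OC1[C@@H]2CC=C(O[Si](C(C)C)(C(C)C)C(C)C)C[C@@]2(C)C=C | intermediate
8 | {3-[(1R,6S)-6-ethenyl-6-methyl-4-(triisopropylsilyloxy)cyclohex-3-en-1-yl]oxiran-2-yl}lithium | [Li]C1OC1[C@@H]2CC=C(O[Si](C(C)C)(C(C)C)C(C)C)C[C@@]2(C)C=C | intermediate
9 | (1aR,1bS,5aR,6aS)-1b-methyl-3-(triisopropylsilyloxy)-1,1a,1b,2,5,5a,6,6a-octahydrocyclopropa[a]inden-6-ol (C4 epimers) | OC1[C@H]2C[C@H]2[C@@]2(C)[C@H]1CC=C(O[Si](C(C)C)(C(C)C)C(C)C)C2 | intermediate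
10 | (1aR,1bS,5aR,6aS)-1b-methyl-3-(triisopropylsilyloxy)-1a,1b,2,5,5a,6a-hexahydrocyclopropa[a]inden-6(1H)-one | O=C1[C@H]2C[C@H]2[C@@]2(C)[C@H]1CC=C(O[Si](C(C)C)(C(C)C)C(C)C)C2 | intermediate
11 | (1aR,1bS,5aS,6aS)-1b-methyl-6-methylidene-3-(triisopropylsilyloxy)-1,1a,1b,2,5,5a,6,6a-octahydrocyclopropa[a]indene | C=C1[C@H]2C[C@H]2[C@@]2(C)[C@H]1CC=C(O[Si](C(C)C)(C(C)C)C(C)C)C2 | intermediate
12 | ethyl pyruvate | CCOC(=O)C(C)=O | starting material
13 | ethyl 2-hydroxy-2-[(1aR,1bS,5aS,6aS)-1b-methyl-6-methylidene-3-oxodecahydrocyclopropa[a]inden-4-yl]propanoate (C7/C11 mixture) | C=C1[C@H]2C[C@H]2[C@@]2(C)[C@H]1CC(C(C)(O)C(=O)OCC)C(=O)C2 | intermediate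
14 | ethyl 2-[(1aR,1bS,5aS,6aS)-1b-methyl-6-methylidene-3-oxooctahydrocyclopropa[a]inden-4-ylidene]propanoate (E/Z) | C=C1[C@H]2C[C@H]2[C@@]2(C)[C@H]1CC(=C(C)C(=O)OCC)C(=O)C2 | intermediate
15 | chloranthalactone A, (1R,3S,5S,10S)-lindena-4(15),7(11),8-trien-12,8-olide | C=C1[C@H]2C[C@H]2[C@@]2(C)[C@H]1CC1=C(C)C(=O)OC1=C2 | intermediate
16 | head-to-head α,α-[2+2] dimer of 15 (cyclobutane C8–C9–C9′–C8′) | C=C1[C@H]2C[C@H]2[C@@]2(C)[C@H]1CC1=C(C)C(=O)O[C@]13[C@H]2[C@H]1[C@@]2(C)[C@@H]4C[C@@H]4C(=C)[C@@H]2CC2=C(C)C(=O)O[C@@]213 | target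

**Totals.** 11 steps in all; longest linear sequence 10 steps (steps 2–11 from 3, or steps 1 and 3–11 from 1).

**Steps most likely to fail**

1. Step 3. The β,β-disubstituted C10 terminus may react too slowly. The reaction could then be diverted into 1,2-addition of the enol ether to the formyl group or cycloaddition at the alkyne, or facial control could be lost. The fallback sets out from 2 and returns at 7. The same catalyst is used with the doubly activated dienophile ethyl (E)-2-methyl-4-oxobut-2-enoate (CCOC(=O)/C(C)=C/C=O, from ethyl tiglate and SeO2). The catalyst-bound formyl group should still direct the diene CH2 next to the silyloxy carbon to C10 and give ethyl (1R,6R)-6-formyl-1-methyl-3-(triisopropylsilyloxy)cyclohex-3-ene-1-carboxylate F1. Corey–Chaykovsky epoxidation (Me3S+ I−, n-BuLi) gives ethyl (1R,6R)-1-methyl-6-(oxiran-2-yl)-3-(triisopropylsilyloxy)cyclohex-3-ene-1-carboxylate F2. i-Bu2AlH at −78 °C reduces the ester to (1R,6R)-1-methyl-6-(oxiran-2-yl)-3-(triisopropylsilyloxy)cyclohex-3-ene-1-carbaldehyde F3, and Ph3P=CH2 converts F3 into 7.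

2. Step 6. The carbenoid may add to the wrong face of the vinyl group (cyclopropane anti to C14), be captured by the electron-rich C7=C8 enol ether, or the oxirane may undergo β-elimination. The fallback sets out from 7 and returns at 9 (its 4β-hydroxy epimer). Excess dimethylsulfonium methylide opens the oxirane at its CH2 end and eliminates to 1-[(1R,6S)-6-ethenyl-6-methyl-4-(triisopropylsilyloxy)cyclohex-3-en-1-yl]prop-2-en-1-ol F4. Ring-closing metathesis with the second-generation Grubbs catalyst RuCl2(=CHPh)(PCy3)(H2IMes) closes ring A as trans-fused 3a-methyl-5-(triisopropylsilyloxy)-3a,4,7,7a-tetrahydro-1H-inden-1-ol F5. Dess–Martin oxidation gives the corresponding inden-1-one F6. NaBH4/CeCl3·7H2O should deliver hydride to the α face (anti to C14 and C6) and give the 1β-alcohol F7, with the hydroxyl syn to the angular methyl. Hydroxyl-directed Simmons–Smith cyclopropanation (Et2Zn, CH2I2, one equivalent of carbenoid on the zinc alkoxide, to spare the enol ether) then adds C2 syn to the hydroxyl group and to C14.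

3. Step 9. The Lewis acid may cause protodesilylation without C–C bond formation, or open the methylidene-cyclopropane unit. The fallback sets out from 11 and returns at 13. Bu4NF/AcOH in THF releases (1aR,1bS,5aS,6aS)-1b-methyl-6-methylideneoctahydrocyclopropa[a]inden-3-one F8. Kinetic deprotonation with LiN(i-Pr)2 at −78 °C should occur at C7 because C9 is neopentyl, and the enolate is trapped with ZnCl2 and ethyl pyruvate.

**Further compounds**
F1 | step 3 | ethyl (1R,6R)-6-formyl-1-methyl-3-(triisopropylsilyloxy)cyclohex-3-ene-1-carboxylate | O=C[C@@H]1CC=C(O[Si](C(C)C)(C(C)C)C(C)C)C[C@@]1(C)C(=O)OCC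
F2 | step 3 | ethyl (1R,6R)-1-methyl-6-(oxiran-2-yl)-3-(triisopropylsilyloxy)cyclohex-3-ene-1-carboxylate | C1OC1[C@@H]2CC=C(O[Si](C(C)C)(C(C)C)C(C)C)C[C@@]2(C)C(=O)OCC
F3 | step 3 | (1R,6R)-1-methyl-6-(oxiran-2-yl)-3-(triisopropylsilyloxy)cyclohex-3-ene-1-carbaldehyde | C1OC1[C@@H]2CC=C(O[Si](C(C)C)(C(C)C)C(C)C)C[C@@]2(C)C=O
F4 | step 6 | 1-[(1R,6S)-6-ethenyl-6-methyl-4-(triisopropylsilyloxy)cyclohex-3-en-1-yl]prop-2-en-1-ol | C=CC(O)[C@@H]1CC=C(O[Si](C(C)C)(C(C)C)C(C)C)C[C@@]1(C)C=C
F5 | step 6 | trans-fused 3a-methyl-5-(triisopropylsilyloxy)-3a,4,7,7a-tetrahydro-1H-inden-1-ol (C1 epimers) | OC1C=C[C@@]2(C)[C@H]1CC=C(O[Si](C(C)C)(C(C)C)C(C)C)C2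
F6 | step 6 | trans-fused 3a-methyl-5-(triisopropylsilyloxy)-3a,4,7,7a-tetrahydro-1H-inden-1-one | O=C1C=C[C@@]2(C)[C@H]1CC=C(O[Si](C(C)C)(C(C)C)C(C)C)C2
F7 | step 6 | trans-fused 3a-methyl-5-(triisopropylsilyloxy)-3a,4,7,7a-tetrahydro-1H-inden-1-ol, hydroxyl syn to the 3a-methyl | O[C@H]1C=C[C@@]2(C)[C@H]1CC=C(O[Si](C(C)C)(C(C)C)C(C)C)C2
F8 | step 9 | (1aR,1bS,5aS,6aS)-1b-methyl-6-methylideneoctahydrocyclopropa[a]inden-3-one | C=C1[C@H]2C[C@H]2[C@@]2(C)[C@H]1CCC(=O)C2
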